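The cyclohexenone (numbered as cyclohex-2-en-1-one) is opened between the carbinol carbon C5 and the quaternary carbon C6: C5(OH)–C6(CH3)2–C1(=O) is a β-hydroxy ketone. This bond is closed late by an intramolecular Mukaiyama aldol reaction that forms the ring and sets C5 trans to the C4 methyl group in one operation. Its precursor is an acyclic α-methyl aldehyde carrying a tetrasubstituted silyl enol ether on a Z-trisubstituted alkene. The alkene comes from an alkyne by hydroxyl-directed trans-hydrostannation and Stille acylation; the alkyne joins a four-carbon unit from methyl (R)-3-hydroxy-2-methylpropanoate to O-methyl-D-serine, and the lipid acid is attached early as its amide.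

Key step: step 23

Remark: ring locants follow cyclohex-2-en-1-one (C1 carbonyl, C2 side-chain carbon, C4 methyl, C5 hydroxyl, C6 gem-dimethyl), C1' is the side-chain carbinol carbon and C2' the nitrogen-bearing carbon; the sense of induction in steps 2, 4 and 14 is assigned by analogy with the standard substrates of these reagent-controlled reactions.

**Fragment 1: the lipid acid**

Step 1
Reactants: 1 non-1-yne
Product: 3 (2E)-3-methyldec-2-en-1-ol, via alkenylalane 2 (not isolated)
Conditions: Me3Al, Cp2ZrCl2 (20 mol %), CH2Cl2, rt; then n-BuLi, (CH2O)n, THF, −78 °C → rt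
Reagents that add atoms: trimethylaluminium C[Al](C)C; formaldehyde (as paraformaldehyde) C=O
Why: Negishi carboalumination adds methyl and aluminium syn across the terminal alkyne with aluminium at the terminus, and the derived alanate is hydroxymethylated with retention, so the trisubstituted alkene should form as the E isomer only.

Step 2
Reactants: 3 (2E)-3-methyldec-2-en-1-ol
Product: 4 (3S)-3-methyldecan-1-ol
Conditions: Ru(OAc)2[(R)-BINAP] (0.5 mol %), H2 (100 atm), MeOH, 20 °C
Reagents that add atoms: none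
Why: Ruthenium–BINAP asymmetric hydrogenation of an allylic alcohol (the geraniol-to-citronellol reaction type) sets C3 by catalyst control, the (R)-ligand being expected to give the 3S alcohol from the E alkene; this centre becomes C9 of the acid.

Step 3
Reactants: 4 (3S)-3-methyldecan-1-ol
Product: 5 (3S)-3-methyldecanal
Conditions: TEMPO (10 mol %), PhI(OAc)2, CH2Cl2, rt
Reagents that add atoms: none
Why: Nitroxyl-catalysed oxidation of a primary alcohol stops at the aldehyde and does not touch the β-stereocentre.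

Step 4
Reactants: 5 (3S)-3-methyldecanal
Product: 6 (4S,6S)-6-methyltridec-1-en-4-ol
Conditions: (−)-Ipc2B(allyl), Et2O, −78 °C; then NaOH, H2O2
Reagents that add atoms: (−)-B-allyldiisopinocampheylborane C=CCB([C@H]1[C@H](C)[C@H]2C[C@@H](C1)C2(C)C)[C@H]1[C@H](C)[C@H]2C[C@@H](C1)C2(C)C
Why: Brown allylation through a chair transition state, in which the reagent derived from (+)-α-pinene should override the weak bias of the remote methyl group and deliver the 4S carbinol (C7 of the acid).

Step 5
Reactants: 6 (4S,6S)-6-methyltridec-1-en-4-ol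
Product: 7 (4S,6S)-4-methoxy-6-methyltridec-1-ene
Conditions: NaH, MeI, THF, 0 °C → rt
Reagents that add atoms: iodomethane CI
Why: Williamson etherification of the sodium alkoxide; no stereocentre is involved.

Step 6
Reactants: 7 (4S,6S)-4-methoxy-6-methyltridec-1-ene
Product: 9 (3R,5S)-3-methoxy-5-methyldodecanal, via ozonide 8 (not isolated)
Conditions: O3, CH2Cl2, −78 °C; then PPh3
Reagents that add atoms: ozone [O-][O+]=O
Why: Ozonolysis of the terminal alkene with reductive work-up leaves the ether and the saturated chain untouched, and the β-methoxy aldehyde is used crude to avoid β-elimination.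

Step 7
Reactants: 9 (3R,5S)-3-methoxy-5-methyldodecanal
Product: 11 (5R,7S)-5-methoxy-7-methyltetradec-1-en-3-yl acetate, via bromomagnesium alkoxide 10 (not isolated)
Conditions: CH2=CHMgBr, THF, −78 °C; then Ac2O, −78 °C → rt
Reagents that add atoms: vinylmagnesium bromide C=C[Mg]Br; acetic anhydride CC(=O)OC(C)=O
Why: Grignard addition followed by O-acetylation of the magnesium alkoxide in the same flask; the new carbinol centre is not controlled and need not be, because step 8 destroys it.

Step 8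
Reactants: 11 (5R,7S)-5-methoxy-7-methyltetradec-1-en-3-yl acetate
Product: 14 (4E,7R,9S)-7-methoxy-9-methylhexadec-4-enoic acid, via silyl ketene acetal 12 (not isolated), via trimethylsilyl ester 13 (not isolated)
Conditions: LiN(iPr)2, Me3SiCl, THF, −78 °C → 60 °C; then 1 M HCl
Reagents that add atoms: none
Why: Ireland–Claisen rearrangement through a chair transition state with the alkyl chain equatorial should give the E-configured C4–C5 alkene and turns the acetate carbons into C1–C2 of the acid, while C7 and C9 are untouched.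

**Fragment 2: the alkyne**

Step 9
Reactants: 15 methyl (2R)-3-hydroxy-2-methylpropanoate
Product: 16 methyl (2R)-3-{[tert-butyl(dimethyl)silyl]oxy}-2-methylpropanoate
Conditions: TBSCl, imidazole, CH2Cl2, rt
Reagents that add atoms: tert-butyldimethylsilyl chloride CC(C)(C)[Si](C)(C)Cl
Why: Standard silylation of the primary alcohol.

Step 10
Reactants: 16 methyl (2R)-3-{[tert-butyl(dimethyl)silyl]oxy}-2-methylpropanoate
Product: 17 (2R)-3-{[tert-butyl(dimethyl)silyl]oxy}-2-methylpropanal
Conditions: iBu2AlH (1.1 equiv), CH2Cl2, −78 °C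
Reagents that add atoms: none
Why: Low-temperature half-reduction of the methyl ester through the stable aluminium hemiacetal, under which the α-stereocentre is not enolised.

Step 11
Reactants: 17 (2R)-3-{[tert-butyl(dimethyl)silyl]oxy}-2-methylpropanal
Product: 18 tert-butyl(dimethyl){[(2S)-2-methylbut-3-yn-1-yl]oxy}silane
Conditions: dimethyl (1-diazo-2-oxopropyl)phosphonate, K2CO3, MeOH, 0 °C → rt
Reagents that add atoms: dimethyl (1-diazo-2-oxopropyl)phosphonate COP(=O)(OC)C(=[N+]=[N-])C(C)=O
Why: Ohira–Bestmann (Seyferth–Gilbert) homologation under mild carbonate conditions should give the terminal alkyne without epimerising the adjacent methyl-bearing centre, which becomes ring C4 (the descriptor changes only because the priorities change).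

**Union and head group**

Step 12
Reactants: 19 N-Boc-O-methyl-D-serine
Product: 20 tert-butyl N-[(2R)-1-methoxy-3-[methoxy(methyl)amino]-3-oxopropan-2-yl]carbamate
Conditions: MeNH(OMe)·HCl, EDC·HCl, HOBt, N-methylmorpholine, CH2Cl2, 0 °C → rt
Reagents that add atoms: N,O-dimethylhydroxylamine hydrochloride CNOC.Cl
Why: Carbodiimide coupling of a urethane-protected amino acid, which does not racemise through an oxazolone, gives the Weinreb amide.

Step 13
Reactants: 18 tert-butyl(dimethyl){[(2S)-2-methylbut-3-yn-1-yl]oxy}silane and 20 tert-butyl N-[(2R)-1-methoxy-3-[methoxy(methyl)amino]-3-oxopropan-2-yl]carbamate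
Product: 22 tert-butyl N-[(2R,6S)-7-{[tert-butyl(dimethyl)silyl]oxy}-1-methoxy-6-methyl-3-oxohept-4-yn-2-yl]carbamate, via lithium acetylide 21 (not isolated)
Conditions: 18 (2.2 equiv), n-BuLi, THF, −78 °C; then 20, −78 → −30 °C; AcOH at −78 °C
Reagents that add atoms: none
Why: Acylation of a lithium acetylide by a Weinreb amide stops at the ketone through the chelated tetrahedral intermediate, the first equivalent of acetylide deprotonating the carbamate N–H and thereby shielding the α-centre, and the acidic quench keeps the released amine from adding to the ynone.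

Step 14
Reactants: 22 tert-butyl N-[(2R,6S)-7-{[tert-butyl(dimethyl)silyl]oxy}-1-methoxy-6-methyl-3-oxohept-4-yn-2-yl]carbamate
Product: 23 tert-butyl N-[(2R,3S,6S)-7-{[tert-butyl(dimethyl)silyl]oxy}-3-hydroxy-1-methoxy-6-methylhept-4-yn-2-yl]carbamate
Conditions: RuCl[(R,R)-TsDPEN](p-cymene) (2 mol %), HCO2H/Et3N (5:2), CH2Cl2, rt
Reagents that add atoms: none
Why: Noyori asymmetric transfer hydrogenation of an alkynyl ketone, in which the alkyne takes the place of the aryl group; the (R,R)-catalyst should give the 3S carbinol (C1') by catalyst control, anti to the nitrogen at C2'.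

Step 15
Reactants: 23 tert-butyl N-[(2R,3S,6S)-7-{[tert-butyl(dimethyl)silyl]oxy}-3-hydroxy-1-methoxy-6-methylhept-4-yn-2-yl]carbamate and 14 (4E,7R,9S)-7-methoxy-9-methylhexadec-4-enoic acid
Product: 25 (4E,7R,9S)-N-[(2R,3S,6S)-3,7-dihydroxy-1-methoxy-6-methylhept-4-yn-2-yl]-7-methoxy-9-methylhexadec-4-enamide, via amino diol hydrochloride 24 (not isolated)
Conditions: HCl (4 M in dioxane), MeOH, 0 °C → rt; evaporate; then 14, EDC·HCl, HOBt, iPr2NEt, CH2Cl2, 0 °C → rt
Reagents that add atoms: none
Why: Acidic methanolysis removes the Boc group and the primary silyl ether together, and carbodiimide/HOBt coupling acylates the amine chemoselectively in the presence of both hydroxyl groups; the amide is installed here so that no free amine ever faces the later C1 ketone.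

Step 16
Reactants: 25 (4E,7R,9S)-N-[(2R,3S,6S)-3,7-dihydroxy-1-methoxy-6-methylhept-4-yn-2-yl]-7-methoxy-9-methylhexadec-4-enamide
Product: 26 (2S,5S,6R)-5-hydroxy-7-methoxy-6-{[(4E,7R,9S)-7-methoxy-9-methylhexadec-4-enoyl]amino}-2-methylhept-3-yn-1-yl 2,2-dimethylpropanoate
Conditions: PivCl (1.1 equiv), pyridine, CH2Cl2, −20 → 0 °C
Reagents that add atoms: pivaloyl chloride CC(C)(C)C(Cl)=O
Why: Sterically controlled acylation of the primary over the hindered secondary propargylic alcohol; a pivalate is chosen because it can later be removed by hydride without acid or fluoride.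

Step 17
Reactants: 26 (2S,5S,6R)-5-hydroxy-7-methoxy-6-{[(4E,7R,9S)-7-methoxy-9-methylhexadec-4-enoyl]amino}-2-methylhept-3-yn-1-yl 2,2-dimethylpropanoate
Product: 27 (2S,3Z,5R,6R)-5-hydroxy-7-methoxy-6-{[(4E,7R,9S)-7-methoxy-9-methylhexadec-4-enoyl]amino}-2-methyl-4-(tributylstannyl)hept-3-en-1-yl 2,2-dimethylpropanoate
Conditions: [Cp*RuCl]4 (2.5 mol %), Bu3SnH, CH2Cl2, rt
Reagents that add atoms: tributyltin hydride CCCC[SnH](CCCC)CCCC
Why: Ruthenium-catalysed trans-hydrostannation of a propargylic alcohol, in which hydrogen bonding of the free hydroxyl to the Ru–Cl unit should place tin on the proximal alkyne carbon while hydride adds anti, so that tin ends up cis to the C4 carbon as the ring requires (the C1' descriptor changes only because tin outranks nitrogen).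

Step 18
Reactants: 27 (2S,3Z,5R,6R)-5-hydroxy-7-methoxy-6-{[(4E,7R,9S)-7-methoxy-9-methylhexadec-4-enoyl]amino}-2-methyl-4-(tributylstannyl)hept-3-en-1-yl 2,2-dimethylpropanoate
Product: 28 (2S,3Z,5R,6R)-7-methoxy-6-{[(4E,7R,9S)-7-methoxy-9-methylhexadec-4-enoyl]amino}-2-methyl-4-(tributylstannyl)-5-[(triethylsilyl)oxy]hept-3-en-1-yl 2,2-dimethylpropanoate
Conditions: Et3SiCl, imidazole, DMAP (cat.), DMF, rt
Reagents that add atoms: chlorotriethylsilane CC[Si](Cl)(CC)CC
Why: Silylation of the secondary allylic alcohol so that it can neither be acylated nor add to the dienone in the following steps.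

Step 19
Reactants: 28 (2S,3Z,5R,6R)-7-methoxy-6-{[(4E,7R,9S)-7-methoxy-9-methylhexadec-4-enoyl]amino}-2-methyl-4-(tributylstannyl)-5-[(triethylsilyl)oxy]hept-3-en-1-yl 2,2-dimethylpropanoate
Product: 29 (2S,3Z,5S,6R)-7-methoxy-6-{[(4E,7R,9S)-7-methoxy-9-methylhexadec-4-enoyl]amino}-2-methyl-4-(2-methylprop-2-enoyl)-5-[(triethylsilyl)oxy]hept-3-en-1-yl 2,2-dimethylpropanoate
Conditions: methacryloyl chloride, Pd2(dba)3 (5 mol %), P(2-furyl)3 (20 mol %), THF, 50 °C
Reagents that add atoms: methacryloyl chloride CC(=C)C(Cl)=O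
Why: Stille acylation of an alkenylstannane with an acid chloride proceeds with retention of alkene geometry and installs C1 together with C6 and its two one-carbon substituents as a cross-conjugated dienone.

Step 20
Reactants: 29 (2S,3Z,5S,6R)-7-methoxy-6-{[(4E,7R,9S)-7-methoxy-9-methylhexadec-4-enoyl]amino}-2-methyl-4-(2-methylprop-2-enoyl)-5-[(triethylsilyl)oxy]hept-3-en-1-yl 2,2-dimethylpropanoate
Product: 30 (2S,3Z,5S,6R)-7-methoxy-6-{[(4E,7R,9S)-7-methoxy-9-methylhexadec-4-enoyl]amino}-2-methyl-4-{2-methyl-1-[(triethylsilyl)oxy]prop-1-en-1-yl}-5-[(triethylsilyl)oxy]hept-3-en-1-yl 2,2-dimethylpropanoate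
Conditions: RhCl(PPh3)3 (2 mol %), Et3SiH, toluene, 50 °C
Reagents that add atoms: triethylsilane CC[SiH](CC)CC
Why: Rhodium-catalysed 1,4-hydrosilylation of an enone should occur at the unhindered isopropenyl terminus and not at the trisubstituted enone, giving the tetrasubstituted silyl enol ether regiospecifically and masking the C1 carbonyl.

Step 21
Reactants: 30 (2S,3Z,5S,6R)-7-methoxy-6-{[(4E,7R,9S)-7-methoxy-9-methylhexadec-4-enoyl]amino}-2-methyl-4-{2-methyl-1-[(triethylsilyl)oxy]prop-1-en-1-yl}-5-[(triethylsilyl)oxy]hept-3-en-1-yl 2,2-dimethylpropanoate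
Product: 31 (4E,7R,9S)-N-[(2R,3S,4Z,6S)-7-hydroxy-1-methoxy-6-methyl-4-{2-methyl-1-[(triethylsilyl)oxy]prop-1-en-1-yl}-3-[(triethylsilyl)oxy]hept-4-en-2-yl]-7-methoxy-9-methylhexadec-4-enamide
Conditions: iBu2AlH (3.5 equiv), CH2Cl2, −78 °C; aq. potassium sodium tartrate
Reagents that add atoms: none
Why: Reductive cleavage of the pivalate by an aluminium hydride at low temperature, under which the silyl enol ether, the silyl ether and the N-deprotonated secondary amide are inert.

Step 22
Reactants: 31 (4E,7R,9S)-N-[(2R,3S,4Z,6S)-7-hydroxy-1-methoxy-6-methyl-4-{2-methyl-1-[(triethylsilyl)oxy]prop-1-en-1-yl}-3-[(triethylsilyl)oxy]hept-4-en-2-yl]-7-methoxy-9-methylhexadec-4-enamide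
Product: 32 (4E,7R,9S)-N-[(2R,3S,4Z,6S)-1-methoxy-6-methyl-4-{2-methyl-1-[(triethylsilyl)oxy]prop-1-en-1-yl}-7-oxo-3-[(triethylsilyl)oxy]hept-4-en-2-yl]-7-methoxy-9-methylhexadec-4-enamide
Conditions: Dess–Martin periodinane, NaHCO3, CH2Cl2, 0 °C; used crude at once
Reagents that add atoms: none
Why: Buffered Dess–Martin oxidation of the primary alcohol; because C1 is masked as the enol ether, the hydrogen at C4 is only that of an ordinary α-branched aldehyde and should survive brief handling.

Step 23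
Reactants: 32 (4E,7R,9S)-N-[(2R,3S,4Z,6S)-1-methoxy-6-methyl-4-{2-methyl-1-[(triethylsilyl)oxy]prop-1-en-1-yl}-7-oxo-3-[(triethylsilyl)oxy]hept-4-en-2-yl]-7-methoxy-9-methylhexadec-4-enamide
Product: 33 (4E,7R,9S)-N-[(1S,2R)-1-[(3S,4R)-4-hydroxy-3,5,5-trimethyl-6-oxocyclohex-1-en-1-yl]-3-methoxy-1-[(triethylsilyl)oxy]propan-2-yl]-7-methoxy-9-methylhexadec-4-enamide
Conditions: BF3·OEt2 (3 equiv), CH2Cl2, −78 °C; aq. NaHCO3
Reagents that add atoms: none
Why: Intramolecular Mukaiyama aldol reaction: BF3 activates the aldehyde (C5), the C6 terminus of the tetrasubstituted triethylsilyl enol ether attacks it, and loss of the silyl group from the resulting oxocarbenium ion unveils the C1 ketone, now conjugated with the C2=C3 alkene. The cyclohexenone ring closes in the 6-(enolendo)-exo-trig mode, made possible by the Z geometry that holds C1 and C4 on the same side of the alkene. The only new stereocentre, C5, is controlled by the C4 methyl centre: the methyl group sits pseudo-equatorial, away from the developing gem-dimethyl carbon, and in the open transition state the BF3-bound C=O lies antiperiplanar to the enol C=C, so the oxygen becomes equatorial and trans to the methyl group (5R). The step needs this trans over cis selectivity and an intact C4; a chelated Zimmerman–Traxler array, which would give the cis isomer, is excluded because the silylated enol oxygen cannot bridge to boron, and the bulky OSiEt3 group disfavours the synclinal approach. C4 should survive because C1 is not a carbonyl group until the C–C bond has formed, so its hydrogen is never flanked by an aldehyde and an enone at once, and the nucleophilic carbon bears two identical methyl groups, so no enol ether geometry has to be controlled.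

Step 24
Reactants: 33 (4E,7R,9S)-N-[(1S,2R)-1-[(3S,4R)-4-hydroxy-3,5,5-trimethyl-6-oxocyclohex-1-en-1-yl]-3-methoxy-1-[(triethylsilyl)oxy]propan-2-yl]-7-methoxy-9-methylhexadec-4-enamide
Product: 34 (4E,7R,9S)-N-[(1S,2R)-1-hydroxy-1-[(3S,4R)-4-hydroxy-3,5,5-trimethyl-6-oxocyclohex-1-en-1-yl]-3-methoxypropan-2-yl]-7-methoxy-9-methylhexadec-4-enamide (CNP0168625.1)
Conditions: HF·pyridine, pyridine, THF, 0 °C → rt
Reagents that add atoms: none
Why: Buffered fluoride cleavage of the secondary triethylsilyl ether under conditions that should not provoke retro-aldol cleavage of the β-hydroxy ketone.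

**Compound list**

1 | non-1-yne | C#CCCCCCCC | starting material
2 | dimethyl[(1E)-2-methylnon-1-en-1-yl]alumane | CCCCCCC/C(C)=C/[Al](C)C | intermediate (not isolated)
3 | (2E)-3-methyldec-2-en-1-ol | CCCCCCC/C(C)=C/CO | intermediate
4 | (3S)-3-methyldecan-1-ol | CCCCCCC[C@H](C)CCO | intermediate
5 | (3S)-3-methyldecanal | CCCCCCC[C@H](C)CC=O | intermediate
6 | (4S,6S)-6-methyltridec-1-en-4-ol | CCCCCCC[C@H](C)C[C@H](CC=C)O | intermediate
7 | (4S,6S)-4-methoxy-6-methyltridec-1-ene | CCCCCCC[C@H](C)C[C@H](CC=C)OC | intermediate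
8 | 3-[(2R,4S)-2-methoxy-4-methylundecyl]-1,2,4-trioxolane (ozonide) | CCCCCCC[C@H](C)C[C@H](CC1OCOO1)OC | intermediate (not isolated)
9 | (3R,5S)-3-methoxy-5-methyldodecanal | CCCCCCC[C@H](C)C[C@H](CC=O)OC | intermediate
10 | bromomagnesium (5R,7S)-5-methoxy-7-methyltetradec-1-en-3-olate (both C3 epimers) | CCCCCCC[C@H](C)C[C@H](CC(O[Mg]Br)C=C)OC | intermediate (not isolated)
11 | (5R,7S)-5-methoxy-7-methyltetradec-1-en-3-yl acetate (both C3 epimers) | CCCCCCC[C@H](C)C[C@H](CC(OC(C)=O)C=C)OC | intermediate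
12 | trimethylsilyl ketene acetal of 11 | CCCCCCC[C@H](C)C[C@H](CC(OC(=C)O[Si](C)(C)C)C=C)OC | intermediate (not isolated)
13 | trimethylsilyl (4E,7R,9S)-7-methoxy-9-methylhexadec-4-enoate | CCCCCCC[C@H](C)C[C@H](C/C=C/CCC(=O)O[Si](C)(C)C)OC | intermediate (not isolated)
14 | (4E,7R,9S)-7-methoxy-9-methylhexadec-4-enoic acid | CCCCCCC[C@H](C)C[C@H](C/C=C/CCC(=O)O)OC | intermediate
15 | methyl (2R)-3-hydroxy-2-methylpropanoate | COC(=O)[C@H](C)CO | starting material
16 | methyl (2R)-3-{[tert-butyl(dimethyl)silyl]oxy}-2-methylpropanoate | COC(=O)[C@H](C)CO[Si](C)(C)C(C)(C)C | intermediate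
17 | (2R)-3-{[tert-butyl(dimethyl)silyl]oxy}-2-methylpropanal | O=C[C@H](C)CO[Si](C)(C)C(C)(C)C | intermediate
18 | tert-butyl(dimethyl){[(2S)-2-methylbut-3-yn-1-yl]oxy}silane | C#C[C@H](C)CO[Si](C)(C)C(C)(C)C | intermediate
19 | N-Boc-O-methyl-D-serine, (2R)-2-[(tert-butoxycarbonyl)amino]-3-methoxypropanoic acid | CC(C)(C)OC(=O)N[C@H](COC)C(=O)O | starting material
20 | tert-butyl N-[(2R)-1-methoxy-3-[methoxy(methyl)amino]-3-oxopropan-2-yl]carbamate | CC(C)(C)OC(=O)N[C@H](COC)C(=O)N(C)OC | intermediate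
21 | lithium acetylide of 18 | [Li]C#C[C@H](C)CO[Si](C)(C)C(C)(C)C | intermediate (not isolated)
22 | tert-butyl N-[(2R,6S)-7-{[tert-butyl(dimethyl)silyl]oxy}-1-methoxy-6-methyl-3-oxohept-4-yn-2-yl]carbamate | CC(C)(C)OC(=O)N[C@H](COC)C(=O)C#C[C@H](C)CO[Si](C)(C)C(C)(C)C | intermediate
23 | tert-butyl N-[(2R,3S,6S)-7-{[tert-butyl(dimethyl)silyl]oxy}-3-hydroxy-1-methoxy-6-methylhept-4-yn-2-yl]carbamate | CC(C)(C)OC(=O)N[C@H](COC)[C@@H](O)C#C[C@H](C)CO[Si](C)(C)C(C)(C)C | intermediate
24 | (2R,3S,6S)-2-amino-1-methoxy-6-methylhept-4-yne-3,7-diol hydrochloride | N[C@H](COC)[C@@H](O)C#C[C@H](C)CO.Cl | intermediate (not isolated)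
25 | (4E,7R,9S)-N-[(2R,3S,6S)-3,7-dihydroxy-1-methoxy-6-methylhept-4-yn-2-yl]-7-methoxy-9-methylhexadec-4-enamide | CCCCCCC[C@H](C)C[C@H](C/C=C/CCC(=O)N[C@H](COC)[C@@H](O)C#C[C@H](C)CO)OC | intermediate
26 | (2S,5S,6R)-5-hydroxy-7-methoxy-6-{[(4E,7R,9S)-7-methoxy-9-methylhexadec-4-enoyl]amino}-2-methylhept-3-yn-1-yl 2,2-dimethylpropanoate | CCCCCCC[C@H](C)C[C@H](C/C=C/CCC(=O)N[C@H](COC)[C@@H](O)C#C[C@H](C)COC(=O)C(C)(C)C)OC | intermediate
27 | (2S,3Z,5R,6R)-5-hydroxy-7-methoxy-6-{[(4E,7R,9S)-7-methoxy-9-methylhexadec-4-enoyl]amino}-2-methyl-4-(tributylstannyl)hept-3-en-1-yl 2,2-dimethylpropanoate | CCCCCCC[C@H](C)C[C@H](C/C=C/CCC(=O)N[C@H](COC)[C@@H](O)/C(=C/[C@H](C)COC(=O)C(C)(C)C)[Sn](CCCC)(CCCC)CCCC)OC | intermediate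
28 | 5-O-triethylsilyl ether of 27, (2S,3Z,5R,6R) | CCCCCCC[C@H](C)C[C@H](C/C=C/CCC(=O)N[C@H](COC)[C@@H](O[Si](CC)(CC)CC)/C(=C/[C@H](C)COC(=O)C(C)(C)C)[Sn](CCCC)(CCCC)CCCC)OC | intermediate
29 | (2S,3Z,5S,6R)-7-methoxy-6-{[(4E,7R,9S)-7-methoxy-9-methylhexadec-4-enoyl]amino}-2-methyl-4-(2-methylprop-2-enoyl)-5-[(triethylsilyl)oxy]hept-3-en-1-yl 2,2-dimethylpropanoate | CCCCCCC[C@H](C)C[C@H](C/C=C/CCC(=O)N[C@H](COC)[C@@H](O[Si](CC)(CC)CC)/C(=C/[C@H](C)COC(=O)C(C)(C)C)C(=O)C(C)=C)OC | intermediate
30 | (2S,3Z,5S,6R)-7-methoxy-6-{[(4E,7R,9S)-7-methoxy-9-methylhexadec-4-enoyl]amino}-2-methyl-4-{2-methyl-1-[(triethylsilyl)oxy]prop-1-en-1-yl}-5-[(triethylsilyl)oxy]hept-3-en-1-yl 2,2-dimethylpropanoate | CCCCCCC[C@H](C)C[C@H](C/C=C/CCC(=O)N[C@H](COC)[C@@H](O[Si](CC)(CC)CC)/C(=C/[C@H](C)COC(=O)C(C)(C)C)C(O[Si](CC)(CC)CC)=C(C)C)OC | intermediate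
31 | (4E,7R,9S)-N-[(2R,3S,4Z,6S)-7-hydroxy-1-methoxy-6-methyl-4-{2-methyl-1-[(triethylsilyl)oxy]prop-1-en-1-yl}-3-[(triethylsilyl)oxy]hept-4-en-2-yl]-7-methoxy-9-methylhexadec-4-enamide | CCCCCCC[C@H](C)C[C@H](C/C=C/CCC(=O)N[C@H](COC)[C@@H](O[Si](CC)(CC)CC)/C(=C/[C@H](C)CO)C(O[Si](CC)(CC)CC)=C(C)C)OC | intermediate
32 | (4E,7R,9S)-N-[(2R,3S,4Z,6S)-1-methoxy-6-methyl-4-{2-methyl-1-[(triethylsilyl)oxy]prop-1-en-1-yl}-7-oxo-3-[(triethylsilyl)oxy]hept-4-en-2-yl]-7-methoxy-9-methylhexadec-4-enamide | CCCCCCC[C@H](C)C[C@H](C/C=C/CCC(=O)N[C@H](COC)[C@@H](O[Si](CC)(CC)CC)/C(=C/[C@H](C)C=O)C(O[Si](CC)(CC)CC)=C(C)C)OC | intermediate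
33 | (4E,7R,9S)-N-[(1S,2R)-1-[(3S,4R)-4-hydroxy-3,5,5-trimethyl-6-oxocyclohex-1-en-1-yl]-3-methoxy-1-[(triethylsilyl)oxy]propan-2-yl]-7-methoxy-9-methylhexadec-4-enamide | CCCCCCC[C@H](C)C[C@H](C/C=C/CCC(=O)N[C@H](COC)[C@@H](O[Si](CC)(CC)CC)C1=C[C@H](C)[C@@H](O)C(C)(C)C1=O)OC | intermediate
34 | (4E,7R,9S)-N-[(1S,2R)-1-hydroxy-1-[(3S,4R)-4-hydroxy-3,5,5-trimethyl-6-oxocyclohex-1-en-1-yl]-3-methoxypropan-2-yl]-7-methoxy-9-methylhexadec-4-enamide | CCCCCCC[C@H](C)C[C@H](C/C=C/CCC(=O)N[C@H](COC)[C@@H](O)C1=C[C@H](C)[C@@H](O)C(C)(C)C1=O)OC | target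

**Step count and risk**

Total step count: 24. Longest linear sequence: 18 steps (steps 1–8 and 15–24, from 1 to 34).

Steps most likely to fail:

Step 23. What may go wrong is poor facial selectivity at the aldehyde (a synclinal instead of an antiperiplanar approach, leading to the 5-epimer), or protodesilylation of the enol ether and enolisation at C4 under the Lewis acid. The fallback sets out from 32 and closes the ring by Lewis-base instead of Lewis-acid activation. Catalytic Bu4N[Ph3SiF2] in THF at −78 °C should release the tetrabutylammonium enolate, which adds to the aldehyde through an extended transition state in which charge repulsion holds the two oxygen atoms apart (oxygen again equatorial, trans to the methyl group). Silyl transfer to the aldolate should then give the 5-O-triethylsilyl ether of 33, the bis(silyl) ether F1. Desilylation of F1 under the conditions of step 24 rejoins the route at 34.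

Step 19. What may go wrong is slow transmetalation at the hindered, fully substituted alkenyl–tin carbon, so that protodestannylation and decomposition of the acid chloride take over. The fallback sets out from 28: iododestannylation (I2, CH2Cl2, 0 °C) with retention gives the alkenyl iodide F2. A carbonylative Stille coupling of F2 with tributyl(isopropenyl)stannane under CO (1 atm, Pd(PPh3)4, THF, 50 °C) should then give 29, where the route continues.

Step 20. What may go wrong is loss of chemoselectivity between the two enone termini, 1,2-hydrosilylation of the ketone, or cyclisation and polymerisation of the dienone. The fallback sets out from 28 and avoids the dienone: Stille acylation with 2-methylpropanoyl chloride under the conditions of step 19 gives the isopropyl ketone F3. Soft enolisation of F3 (Et3SiOTf, Et3N, CH2Cl2, −78 °C) should remove the α'-hydrogen, because the γ-hydrogen at C4 is held in the plane of the alkene by allylic strain, and returns to the route at 30.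

Further compounds
F1 | step 23 | (4E,7R,9S)-N-[(1S,2R)-3-methoxy-1-[(triethylsilyl)oxy]-1-{(3S,4R)-3,5,5-trimethyl-6-oxo-4-[(triethylsilyl)oxy]cyclohex-1-en-1-yl}propan-2-yl]-7-methoxy-9-methylhexadec-4-enamide | CCCCCCC[C@H](C)C[C@H](C/C=C/CCC(=O)N[C@H](COC)[C@@H](O[Si](CC)(CC)CC)C1=C[C@H](C)[C@@H](O[Si](CC)(CC)CC)C(C)(C)C1=O)OC
F2 | step 19 | (2S,3Z,5R,6R)-4-iodo-7-methoxy-6-{[(4E,7R,9S)-7-methoxy-9-methylhexadec-4-enoyl]amino}-2-methyl-5-[(triethylsilyl)oxy]hept-3-en-1-yl 2,2-dimethylpropanoate | CCCCCCC[C@H](C)C[C@H](C/C=C/CCC(=O)N[C@H](COC)[C@@H](O[Si](CC)(CC)CC)/C(I)=C/[C@H](C)COC(=O)C(C)(C)C)OC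
F3 | step 20 | (2S,3Z,5S,6R)-7-methoxy-6-{[(4E,7R,9S)-7-methoxy-9-methylhexadec-4-enoyl]amino}-2-methyl-4-(2-methylpropanoyl)-5-[(triethylsilyl)oxy]hept-3-en-1-yl 2,2-dimethylpropanoate | CCCCCCC[C@H](C)C[C@H](C/C=C/CCC(=O)N[C@H](COC)[C@@H](O[Si](CC)(CC)CC)/C(=C/[C@H](C)COC(=O)C(C)(C)C)C(=O)C(C)C)OC
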